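**Strategy.** Ring C of the flavan-3,4-diol is cut at O1–C2 and C4a–C4, which leaves a symmetric ring A resorcinol and a C2–C3–C4 unit at the level of a trans-α,β-epoxy aldehyde. The key step exploits that C4 is a benzylic carbinol ortho to O1 and that C2 is a benzylic C–O carbon anti to the C3 hydroxyl: in one flask the magnesium aryloxide adds its only free ring carbon (C4a) to the aldehyde (C4) under chelation control, and the neighbouring aryloxide oxygen (O1) opens the epoxide at C2 with inversion, closing ring C with all three stereocenters in place. Silyl ethers allow a fluoride deprotection that spares the C4 hydroxyl.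

Key step: step 9

Remark: atom and ring labels (O1, C2, C3, C4, C4a; ring A = pentaoxygenated benzene ring, ring B = trihydroxyphenyl ring, ring C = pyran ring) follow flavan numbering; TBS = tert-butyldimethylsilyl.

**Route**

Step 1
Reactants: 1 2,6-dimethoxyphenol
Product: 2 tert-butyl(2,6-dimethoxyphenoxy)dimethylsilane
Conditions: TBSCl (1.2 equiv), imidazole (2.5 equiv), DMF, rt
Reagents that add atoms: tert-butyldimethylsilyl chloride, CC(C)(C)[Si](C)(C)Cl
Why: Standard silylation of a phenol (silyl chloride and imidazole) should cap the hydroxyl that becomes the C7 oxygen, so that the two methoxy groups and not a free para-directing phenol steer the bromination that follows.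

Step 2
Reactants: 2 tert-butyl(2,6-dimethoxyphenoxy)dimethylsilane
Product: 3 tert-butyl(3,5-dibromo-2,6-dimethoxyphenoxy)dimethylsilane
Conditions: NBS (2.1 equiv), MeCN, 0 °C → rt
Reagents that add atoms: N-bromosuccinimide, O=C1CCC(=O)N1Br
Why: Electrophilic aromatic bromination should place each bromine ortho to one methoxy group and para to the other, as in the bromination of 1,2,3-trimethoxybenzene, because the flanked central silyloxy group is twisted out of conjugation and activates its para position least.

Step 3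
Reactants: 3 tert-butyl(3,5-dibromo-2,6-dimethoxyphenoxy)dimethylsilane
Product: 6 5-[(tert-butyldimethylsilyl)oxy]-4,6-dimethoxybenzene-1,3-diol, via dilithioarene 4 (not isolated), via bis(diisopropyl boronate) 5 (not isolated)
Conditions: n-BuLi (2.4 equiv), THF, −78 → −40 °C; B(OiPr)3 (4 equiv), −78 °C → rt; then AcOH, 30% aq H2O2, 0 °C → rt
Reagents that add atoms: hydrogen peroxide, OO (n-butyllithium, [Li]CCCC, and triisopropyl borate, CC(C)OB(OC(C)C)OC(C)C, put lithium and boron into 4 and 5 only)
Why: Double bromine–lithium exchange is assisted by the methoxy group ortho to each new carbon–lithium bond, and borate trapping followed by peroxide oxidation of the aryl boronates (1,2-shift of aryl from boron to oxygen) should give the two phenols under weakly acidic conditions that spare the aryl silyl ether.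

Step 4
Reactants: 7 3,4,5-trihydroxybenzaldehyde
Product: 8 3,4,5-tris[(tert-butyldimethylsilyl)oxy]benzaldehyde
Conditions: TBSCl (3.6 equiv), imidazole (7 equiv), DMF, rt
Reagents that add atoms: tert-butyldimethylsilyl chloride, CC(C)(C)[Si](C)(C)Cl
Why: Exhaustive phenol silylation is routine, and silyl ethers are chosen for ring B because the benzylic C4 hydroxyl of the final diol would not survive the hydrogenolysis that benzyl ethers need and because bulky silyloxy groups are weak donors that keep the later benzylic epoxide from ionising.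

Step 5
Reactants: 8 3,4,5-tris[(tert-butyldimethylsilyl)oxy]benzaldehyde
Product: 9 ethyl (E)-3-{3,4,5-tris[(tert-butyldimethylsilyl)oxy]phenyl}prop-2-enoate
Conditions: Ph3P=CHCO2Et (1.3 equiv), toluene, 80 °C
Reagents that add atoms: ethyl (triphenylphosphoranylidene)acetate, CCOC(=O)C=P(c1ccccc1)(c1ccccc1)c1ccccc1
Why: Wittig olefination with a stabilised ylide is E-selective and runs under neutral conditions that leave the aryl silyl ethers intact.

Step 6
Reactants: 9 ethyl (E)-3-{3,4,5-tris[(tert-butyldimethylsilyl)oxy]phenyl}prop-2-enoate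
Product: 10 (E)-3-{3,4,5-tris[(tert-butyldimethylsilyl)oxy]phenyl}prop-2-en-1-ol
Conditions: i-Bu2AlH (2.5 equiv), CH2Cl2, −78 °C; aqueous potassium sodium tartrate
Reagents that add atoms: none
Why: 1,2-Reduction of the conjugated ester with diisobutylaluminium hydride at low temperature should give the E-allylic alcohol without touching the alkene or the silyl ethers.

Step 7
Reactants: 10 (E)-3-{3,4,5-tris[(tert-butyldimethylsilyl)oxy]phenyl}prop-2-en-1-ol
Product: 11 [(2S,3S)-3-{3,4,5-tris[(tert-butyldimethylsilyl)oxy]phenyl}oxiran-2-yl]methanol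
Conditions: Ti(OiPr)4 (10 mol%), L-(+)-diethyl tartrate (12 mol%), t-BuOOH (2 equiv), 4 Å molecular sieves, CH2Cl2, −20 °C
Reagents that add atoms: tert-butyl hydroperoxide, CC(C)(C)OO
Why: Katsuki–Sharpless asymmetric epoxidation, in which L-(+)-diethyl tartrate turns E-allylic alcohols into (2S,3S)-epoxy alcohols as it does cinnamyl alcohol, should set both epoxide carbons, that is C3 of the target directly and C2 before its later inversion.

Step 8
Reactants: 11 [(2S,3S)-3-{3,4,5-tris[(tert-butyldimethylsilyl)oxy]phenyl}oxiran-2-yl]methanol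
Product: 12 (2R,3S)-3-{3,4,5-tris[(tert-butyldimethylsilyl)oxy]phenyl}oxirane-2-carbaldehyde
Conditions: Dess–Martin periodinane (1.3 equiv), pyridine, CH2Cl2, 0 °C → rt; used without chromatography
Reagents that add atoms: none
Why: Dess–Martin oxidation buffered with pyridine should give the α,β-epoxy aldehyde without epimerisation or epoxide opening, the change of the C2 descriptor from S to R being only a change of substituent priorities.

Step 9
Reactants: 6 5-[(tert-butyldimethylsilyl)oxy]-4,6-dimethoxybenzene-1,3-diol; 12 (2R,3S)-3-{3,4,5-tris[(tert-butyldimethylsilyl)oxy]phenyl}oxirane-2-carbaldehyde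
Product: 15 (2R,3S,4R)-7-[(tert-butyldimethylsilyl)oxy]-6,8-dimethoxy-2-{3,4,5-tris[(tert-butyldimethylsilyl)oxy]phenyl}-3,4-dihydro-2H-chromene-3,4,5-triol, via bis(bromomagnesium) aryloxide 13 (not isolated), via magnesium epoxy alkoxide 14 (not isolated)
Conditions: 6, EtMgBr (2.0 equiv), Et2O, 0 °C; solvent exchange to CH2Cl2; 12 (1.0 equiv), −40 °C → rt; pH 7 phosphate buffer
Reagents that add atoms: ethylmagnesium bromide, CC[Mg]Br (magnesium and bromine stay in 13 and 14 only and no atom of it in 15)
Why: Proposed new method: the bis(bromomagnesium) aryloxide 13 should bind the aldehyde of 12 at magnesium and add its one unsubstituted ring carbon (the later C4a) to the carbonyl through a closed six-membered transition state, after which the magnesium alkoxide 14 holds the epoxide oxygen in a chelate and the neighbouring aryloxide oxygen (the later O1) opens the epoxide at the benzylic carbon by SN2. The closest known reaction types are the ortho-specific hydroxyalkylation of magnesium phenoxides with α-oxygenated aldehydes and the 6-endo opening of aryl epoxides by an ortho phenol used in flavan-3-ol and dihydroflavonol syntheses, together with the chelate-directed opening of 2,3-epoxy alcohols at the carbon remote from the carbinol; their union on an α,β-epoxy aldehyde as a one-flask (3+3) annulation is the untested part. Ring C is closed in the 6-endo-tet mode. C4 is set in the addition by chelation of the carbonyl and epoxide oxygens to magnesium (Cram chelate model, attack on the face away from the epoxide carbon, which gives the 3,4-threo and thus 3,4-trans 4R carbinol), C3 is carried over unchanged from the epoxide, and C2 is set by inversion at the benzylic epoxide carbon, which turns the trans-epoxide into the 2,3-trans ring (2R,3S). The step needs carbon in place of oxygen attack at the single free ring position (secured by the magnesium template and by the symmetry of 6, whose two hydroxyls are equivalent, so either may close the ring), the chelate face at the carbonyl, 6-endo in place of 5-exo opening (benzylic activation plus the alkoxide–epoxide chelate) and SN2 in place of SN1 opening (the twisted, weakly donating silyloxy groups of ring B disfavour a benzylic cation).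

Step 10
Reactants: 15 (2R,3S,4R)-7-[(tert-butyldimethylsilyl)oxy]-6,8-dimethoxy-2-{3,4,5-tris[(tert-butyldimethylsilyl)oxy]phenyl}-3,4-dihydro-2H-chromene-3,4,5-triol
Product: 16 (2R,3S,4R)-6,8-dimethoxy-2-(3,4,5-trihydroxyphenyl)-3,4-dihydro-2H-chromene-3,4,5,7-tetrol (CNP0305400.1)
Conditions: TBAF (4.4 equiv), AcOH (4.4 equiv), THF, 0 °C, under argon; Sephadex LH-20
Reagents that add atoms: none
Why: Fluoride-induced cleavage of the four aryl silyl ethers, buffered with acetic acid so that the medium stays near neutral, should free the phenols without ionising the benzylic C4 hydroxyl or oxidising the pyrogallol ring, and touches no stereocenter.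

**Compound list**

1 | 2,6-dimethoxyphenol | COc1cccc(OC)c1O | starting material
2 | tert-butyl(2,6-dimethoxyphenoxy)dimethylsilane | COc1cccc(OC)c1O[Si](C)(C)C(C)(C)C | intermediate
3 | tert-butyl(3,5-dibromo-2,6-dimethoxyphenoxy)dimethylsilane | COc1c(Br)cc(Br)c(OC)c1O[Si](C)(C)C(C)(C)C | intermediate
4 | {5-[(tert-butyldimethylsilyl)oxy]-4,6-dimethoxy-1,3-phenylene}dilithium | [Li]c1cc([Li])c(OC)c(O[Si](C)(C)C(C)(C)C)c1OC | intermediate (not isolated)
5 | tetraisopropyl {5-[(tert-butyldimethylsilyl)oxy]-4,6-dimethoxy-1,3-phenylene}bis(boronate) | CC(C)OB(OC(C)C)c1cc(B(OC(C)C)OC(C)C)c(OC)c(O[Si](C)(C)C(C)(C)C)c1OC | intermediate (not isolated)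
6 | 5-[(tert-butyldimethylsilyl)oxy]-4,6-dimethoxybenzene-1,3-diol | COc1c(O)cc(O)c(OC)c1O[Si](C)(C)C(C)(C)C | intermediate
7 | 3,4,5-trihydroxybenzaldehyde | O=Cc1cc(O)c(O)c(O)c1 | starting material
8 | 3,4,5-tris[(tert-butyldimethylsilyl)oxy]benzaldehyde | O=Cc1cc(O[Si](C)(C)C(C)(C)C)c(O[Si](C)(C)C(C)(C)C)c(O[Si](C)(C)C(C)(C)C)c1 | intermediate
9 | ethyl (E)-3-{3,4,5-tris[(tert-butyldimethylsilyl)oxy]phenyl}prop-2-enoate | CCOC(=O)/C=C/c1cc(O[Si](C)(C)C(C)(C)C)c(O[Si](C)(C)C(C)(C)C)c(O[Si](C)(C)C(C)(C)C)c1 | intermediate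
10 | (E)-3-{3,4,5-tris[(tert-butyldimethylsilyl)oxy]phenyl}prop-2-en-1-ol | OC/C=C/c1cc(O[Si](C)(C)C(C)(C)C)c(O[Si](C)(C)C(C)(C)C)c(O[Si](C)(C)C(C)(C)C)c1 | intermediate
11 | [(2S,3S)-3-{3,4,5-tris[(tert-butyldimethylsilyl)oxy]phenyl}oxiran-2-yl]methanol | OC[C@@H]1O[C@H]1c2cc(O[Si](C)(C)C(C)(C)C)c(O[Si](C)(C)C(C)(C)C)c(O[Si](C)(C)C(C)(C)C)c2 | intermediate
12 | (2R,3S)-3-{3,4,5-tris[(tert-butyldimethylsilyl)oxy]phenyl}oxirane-2-carbaldehyde | O=C[C@@H]1O[C@H]1c2cc(O[Si](C)(C)C(C)(C)C)c(O[Si](C)(C)C(C)(C)C)c(O[Si](C)(C)C(C)(C)C)c2 | intermediate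
13 | bis(bromomagnesium) 5-[(tert-butyldimethylsilyl)oxy]-4,6-dimethoxybenzene-1,3-diolate | COc1c(O[Mg]Br)cc(O[Mg]Br)c(OC)c1O[Si](C)(C)C(C)(C)C | intermediate (not isolated)
14 | bis(bromomagnesium) salt of (R)-{4-[(tert-butyldimethylsilyl)oxy]-2,6-dihydroxy-3,5-dimethoxyphenyl}[(2S,3S)-3-{3,4,5-tris[(tert-butyldimethylsilyl)oxy]phenyl}oxiran-2-yl]methanol | COc1c(O[Mg]Br)c([C@@H](O[Mg]Br)[C@@H]2O[C@H]2c3cc(O[Si](C)(C)C(C)(C)C)c(O[Si](C)(C)C(C)(C)C)c(O[Si](C)(C)C(C)(C)C)c3)c(O)c(OC)c1O[Si](C)(C)C(C)(C)C | intermediate (not isolated)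
15 | (2R,3S,4R)-7-[(tert-butyldimethylsilyl)oxy]-6,8-dimethoxy-2-{3,4,5-tris[(tert-butyldimethylsilyl)oxy]phenyl}-3,4-dihydro-2H-chromene-3,4,5-triol | COc1c(O[Si](C)(C)C(C)(C)C)c(OC)c2c(c1O)[C@@H](O)[C@H](O)[C@@H](c3cc(O[Si](C)(C)C(C)(C)C)c(O[Si](C)(C)C(C)(C)C)c(O[Si](C)(C)C(C)(C)C)c3)O2 | intermediate
16 | (2R,3S,4R)-6,8-dimethoxy-2-(3,4,5-trihydroxyphenyl)-3,4-dihydro-2H-chromene-3,4,5,7-tetrol | COc1c(O)c(OC)c2c(c1O)[C@@H](O)[C@H](O)[C@@H](c1cc(O)c(O)c(O)c1)O2 | target

**Step count and risks**

Total step count: 10. Longest linear sequence: 7 steps (steps 4 to 10, from 7 to 16).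

Steps most likely to fail:

1. Step 9 (Proposed new method). The addition may take the non-chelated carbonyl face and give the C4 epimer. The epoxide may open in the 5-exo sense, by bromide, or after a Payne-type migration. A benzylic cation at C2 would erode the 2,3-trans relationship. The fallback makes the two bonds one after the other by known reactions, sets out from 6 (with 12) and comes back at 15. Compound 6 would be converted with MOMCl and i-Pr2NEt in CH2Cl2 into the bis(methoxymethyl) ether F1. Lithiation of the ring carbon between the two acetal oxygens (n-BuLi, THF, 0 °C) and addition to 12 at −78 °C should give the epoxy alcohol F2 as a mixture at the carbinol. Dess–Martin oxidation would remove that centre and give the epoxy ketone F3. HCl in MeOH–THF would cleave the acetals, and the freed phenol should then open the epoxide at the benzylic carbon with inversion (the classical chalcone epoxide cyclisation) to give the 2,3-trans dihydroflavonol F4. NaBH4 in EtOH at 0 °C, which is known to reduce 2,3-trans dihydroflavonols to 3,4-trans diols, would return the route to 15.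

2. Step 10. The benzylic C4 hydroxyl may ionise, or the freed polyphenol may oxidise in air, during desilylation and purification. The fallback moves the formation of the sensitive diol to the very end; it sets out from 15 and comes back at 16. MnO2 in CH2Cl2 at rt would oxidise the benzylic C4 hydroxyl of 15 to the same dihydroflavonol F4. Desilylation at this robust ketone stage (TBAF, AcOH, THF) should give the free dihydroflavonol F5. NaBH4 in EtOH at 0 °C on the unprotected ketone, the classical preparation of 2,3-trans-3,4-trans flavan-3,4-diols, would then give 16.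

3. Step 3. The second bromine–lithium exchange may stay incomplete, and the aryllithium may be protonated or butylated, so that mono-phenol results. The fallback replaces the organolithium by palladium catalysis; it sets out from 3 and comes back at 6. Miyaura borylation of 3 with bis(pinacolato)diboron, Pd(dppf)Cl2 and KOAc in dioxane at 90 °C should give the bis(pinacol boronate) F6, which is isolated. Oxidation with H2O2 and NaHCO3 in THF–water at 0 °C would give 6.

**Further compounds**

F1 | step 9 | tert-butyl[2,6-dimethoxy-3,5-bis(methoxymethoxy)phenoxy]dimethylsilane | COCOc1cc(OCOC)c(OC)c(O[Si](C)(C)C(C)(C)C)c1OC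
F2 | step 9 | {4-[(tert-butyldimethylsilyl)oxy]-3,5-dimethoxy-2,6-bis(methoxymethoxy)phenyl}[(2S,3S)-3-{3,4,5-tris[(tert-butyldimethylsilyl)oxy]phenyl}oxiran-2-yl]methanol (both carbinol epimers) | COCOc1c(C(O)[C@@H]2O[C@H]2c3cc(O[Si](C)(C)C(C)(C)C)c(O[Si](C)(C)C(C)(C)C)c(O[Si](C)(C)C(C)(C)C)c3)c(OCOC)c(OC)c(O[Si](C)(C)C(C)(C)C)c1OC
F3 | step 9 | {4-[(tert-butyldimethylsilyl)oxy]-3,5-dimethoxy-2,6-bis(methoxymethoxy)phenyl}[(2R,3S)-3-{3,4,5-tris[(tert-butyldimethylsilyl)oxy]phenyl}oxiran-2-yl]methanone | COCOc1c(C(=O)[C@@H]2O[C@H]2c3cc(O[Si](C)(C)C(C)(C)C)c(O[Si](C)(C)C(C)(C)C)c(O[Si](C)(C)C(C)(C)C)c3)c(OCOC)c(OC)c(O[Si](C)(C)C(C)(C)C)c1OC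
F4 | step 9 | (2R,3R)-7-[(tert-butyldimethylsilyl)oxy]-3,5-dihydroxy-6,8-dimethoxy-2-{3,4,5-tris[(tert-butyldimethylsilyl)oxy]phenyl}-2,3-dihydro-4H-chromen-4-one | COc1c(O[Si](C)(C)C(C)(C)C)c(OC)c2c(c1O)C(=O)[C@H](O)[C@@H](c3cc(O[Si](C)(C)C(C)(C)C)c(O[Si](C)(C)C(C)(C)C)c(O[Si](C)(C)C(C)(C)C)c3)O2
F5 | step 10 | (2R,3R)-3,5,7-trihydroxy-6,8-dimethoxy-2-(3,4,5-trihydroxyphenyl)-2,3-dihydro-4H-chromen-4-one | COc1c(O)c(OC)c2c(c1O)C(=O)[C@H](O)[C@@H](c3cc(O)c(O)c(O)c3)O2
F6 | step 3 | tert-butyl[2,6-dimethoxy-3,5-bis(4,4,5,5-tetramethyl-1,3,2-dioxaborolan-2-yl)phenoxy]dimethylsilane | COc1c(B2OC(C)(C)C(C)(C)O2)cc(B3OC(C)(C)C(C)(C)O3)c(OC)c1O[Si](C)(C)C(C)(C)C
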